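**Retrosynthetic overview**

1. Feature: the C7 ketone sits next to C6, a corner of the cyclobutane C5–C6–C11–C10 inside the bicyclo[3.1.1]heptenone (pinene-type) unit, which is fused through C5, C10 and C11 to the seven-membered ring C1–C5/C10/C11. The C6–C11 bond can therefore come from moving the one-carbon bridge C11 of a norbornene from a C7 carbinol to C6.
2. Key disconnection: protected enone 29 ⇐ endo C6-amino, C7-hydroxy norbornene 27 by deaminative semipinacol shift. The cyclobutane is made by ring contraction, not by cyclisation.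
3. 27 ⇐ nitro adduct 25 ⇐ one intramolecular Diels–Alder reaction (bonds C5–C10 and C6–C7) of a 5,5-disubstituted 1-siloxycyclopentadiene with a tethered E-nitroalkene; this closes the seven-membered ring and the norbornene together.
4. Diene precursor ⇐ aldol (C11–C1) of 3,5-dimethylcyclopent-2-enone with a cis-acetonide aldehyde made from (R)-glyceraldehyde acetonide and prenyl bromide (C3–C4). C1 is then corrected by oxidation and reduction.
5. Ring order: cyclopentenone (bought), then seven-membered ring plus norbornene (step 14), then cyclobutane (step 16). The two esters are put on last (C1 angelate before acetonide removal, C2 isovalerate at the end).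

Key step: step 16

Remark: the locants C1–C11 used for all intermediates are those of the target ring carbons (C1 angelate carbinol, C2 isovalerate carbinol, C3 free carbinol, C4 CMe2, C5 and C6 cyclobutane CH, C7 ketone, C8=C9(CH3), C10 cyclobutane CH, C11 quaternary methyl carbon). The aldol of step 8 is assumed to follow the closed chair and Felkin–Anh course, which sets C11 correctly but gives C1 as the epimer; steps 9 and 10 correct C1.

**Route**

Step 1
Reactants: 1 (R)-2,3-O-isopropylideneglyceraldehyde; 2 prenyl bromide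
Product: 4 (1S)-1-[(4R)-2,2-dimethyl-1,3-dioxolan-4-yl]-2,2-dimethylbut-3-en-1-ol, via prenylzinc bromide 3 (not isolated)
Conditions: Zn dust, THF/sat. aq. NH4Cl, 0 °C to rt
Reagents that add atoms: none
Why: Barbier allylation in which the allylzinc formed in the flask adds through its gamma carbon (six-membered cyclic transition state), which installs the C4 gem-dimethyl and C5 vinyl unit, and attacks the aldehyde anti to the dioxolane C–O bond (Felkin–Anh), which should set C3 anti (erythro) to C2.

Step 2
Reactants: 4 homoallylic alcohol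
Product: 5 (2R,3S)-4,4-dimethylhex-5-ene-1,2,3-triol
Conditions: AcOH/H2O (4:1), 40 °C
Reagents that add atoms: none
Why: Acid hydrolysis of the terminal acetonide should free the triol without touching the stereocentres or the alkene.

Step 3
Reactants: 5 triol
Product: 6 (2R,3S)-1-[(tert-butyldiphenylsilyl)oxy]-4,4-dimethylhex-5-ene-2,3-diol
Conditions: TBDPSCl, imidazole, CH2Cl2, 0 °C
Reagents that add atoms: tert-butyl(chloro)diphenylsilane, CC(C)(C)[Si](Cl)(c1ccccc1)c1ccccc1
Why: Silylation with a bulky chlorosilane is selective for the single primary hydroxyl over the two hindered secondary ones.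

Step 4
Reactants: 6 silyl ether diol
Product: 7 tert-butyl{[(4R,5S)-2,2-dimethyl-5-(2-methylbut-3-en-2-yl)-1,3-dioxolan-4-yl]methoxy}diphenylsilane
Conditions: Me2C(OMe)2, PPTS (cat.), CH2Cl2, rt
Reagents that add atoms: 2,2-dimethoxypropane, COC(C)(C)OC
Why: Acid-catalysed transketalisation ties the erythro C2/C3 diol into the cis-dioxolane that is carried as far as step 19.

Step 5
Reactants: 7 acetonide silyl ether
Product: 8 [(4R,5S)-2,2-dimethyl-5-(2-methylbut-3-en-2-yl)-1,3-dioxolan-4-yl]methanol
Conditions: TBAF, THF, 0 °C to rt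
Reagents that add atoms: none
Why: Fluoride cleaves the Si–O bond (desilylation) and leaves the acetonide and the alkene untouched.

Step 6
Reactants: 8 primary alcohol
Product: 9 (4S,5S)-2,2-dimethyl-5-(2-methylbut-3-en-2-yl)-1,3-dioxolane-4-carbaldehyde
Conditions: Dess–Martin periodinane, NaHCO3, CH2Cl2, 0 °C to rt
Reagents that add atoms: none
Why: Dess–Martin oxidation under buffered, non-basic conditions should give the aldehyde without epimerising the labile cis-configured C2 centre, and the aldehyde is used at once.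

Step 7
Reactants: 10 3-methylcyclopent-2-en-1-one
Product: 12 3,5-dimethylcyclopent-2-en-1-one (racemic), via lithium dienolate 11 (not isolated)
Conditions: LiN(iPr)2, THF, −78 °C; MeI, −78 to −20 °C
Reagents that add atoms: iodomethane, CI
Why: Kinetic deprotonation takes the alpha-prime proton (C11) of the enone and the cross-conjugated enolate is C-methylated (enolate alkylation), the new centre being racemic and erased again in step 8.

Step 8
Reactants: 12 3,5-dimethylcyclopent-2-en-1-one; 9 cis-dioxolane aldehyde
Product: 14 (5S)-5-{(R)-[(4R,5S)-2,2-dimethyl-5-(2-methylbut-3-en-2-yl)-1,3-dioxolan-4-yl](hydroxy)methyl}-3,5-dimethylcyclopent-2-en-1-one, via lithium enolate 13 (not isolated)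
Conditions: LiN(iPr)2, THF, −78 °C; then 9, −78 °C; AcOH quench at −78 °C
Reagents that add atoms: none
Why: Directed aldol addition in which the tetrasubstituted cross-conjugated enolate should react through a chair Zimmerman–Traxler transition state (ring CH2 C10 anti to the new hydroxyl) on the aldehyde face anti to the C2–O bond (Felkin–Anh), which fixes the quaternary C11 in the target configuration relative to C2 and C3 and gives C1 as the epimer that steps 9 and 10 correct.

Step 9
Reactants: 14 aldol adduct
Product: 15 (5R)-5-{[(4S,5S)-2,2-dimethyl-5-(2-methylbut-3-en-2-yl)-1,3-dioxolan-4-yl]carbonyl}-3,5-dimethylcyclopent-2-en-1-one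
Conditions: Dess–Martin periodinane, NaHCO3, CH2Cl2, 0 °C to rt
Reagents that add atoms: none
Why: Dess–Martin oxidation turns the hindered secondary alcohol into the ketone under neutral conditions that avoid retro-aldol cleavage, and the resulting 1,3-diketone cannot enolise at the quaternary C11.

Step 10
Reactants: 15 diketone
Product: 16 (5S)-5-{(S)-[(4R,5S)-2,2-dimethyl-5-(2-methylbut-3-en-2-yl)-1,3-dioxolan-4-yl](hydroxy)methyl}-3,5-dimethylcyclopent-2-en-1-one
Conditions: NaBH4, MeOH/CH2Cl2 (1:1), −78 to −40 °C
Reagents that add atoms: none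
Why: Chemoselective borohydride reduction in which the non-conjugated alpha-alkoxy ketone should react faster than the enone carbonyl and hydride adds anti to the C2–O bond (Felkin–Anh), which gives the C1 alcohol syn (threo) to C2, that is the target configuration.

Step 11
Reactants: 16 beta-hydroxy enone
Product: 17 C1 tert-butyldimethylsilyl ether of 16 (C11 S; C1 S; dioxolane 4S,5S)
Conditions: TBSOTf, 2,6-lutidine, CH2Cl2, −78 to 0 °C
Reagents that add atoms: tert-butyldimethylsilyl triflate, CC(C)(C)[Si](C)(C)OS(=O)(=O)C(F)(F)F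
Why: A silyl triflate with a hindered base silylates the neopentyl-type secondary alcohol and so blocks retro-aldol cleavage in the basic steps that follow.

Step 12
Reactants: 17 silyl ether with C5 vinyl group
Product: 19 C5 aldehyde (17 with CH=CH2 replaced by CH=O), via vicinal diol 18 (not isolated)
Conditions: OsO4 (cat.), NaIO4, 2,6-lutidine, dioxane/H2O (3:1), rt
Reagents that add atoms: osmium tetroxide, O=[Os](=O)(=O)=O; sodium periodate, [Na+].[O-]I(=O)(=O)=O
Why: Lemieux–Johnson cleavage in which OsO4 dihydroxylates the electron-rich monosubstituted alkene much faster than the electron-poor trisubstituted enone and periodate cleaves the diol to the non-enolisable C5 aldehyde.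

Step 13
Reactants: 19 C5 aldehyde; 20 nitromethane
Product: 23 E-nitroalkene (C5=C6–NO2), via nitro alcohol 21 (not isolated), via nitro mesylate 22 (not isolated)
Conditions: MeNO2, tetramethylguanidine (cat.), THF, 0 °C to rt; evaporate; MsCl, Et3N, CH2Cl2, −20 to 0 °C
Reagents that add atoms: none
Why: Henry addition to the non-enolisable aldehyde followed by mesylation and E1cB elimination should give the thermodynamically preferred E-nitroalkene, which cannot deconjugate because C4 is quaternary.

Step 14
Reactants: 23 E-nitroalkene enone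
Product: 25 nitro Diels–Alder adduct (norbornene with C7–OSiMe3 bridgehead; endo C6–NO2; C4 exo on C5), via silyl dienol ether 24 (not isolated)
Conditions: TMSOTf, Et3N, toluene, 0 °C to rt, then 60 °C
Reagents that add atoms: trimethylsilyl triflate, C[Si](C)(C)OS(=O)(=O)C(F)(F)F
Why: Soft enolisation can only remove a gamma proton because C11 is quaternary, giving a 1-siloxy-3-methylcyclopentadiene that cannot undergo 1,5-hydrogen shifts, and its intramolecular Diels–Alder reaction joins the nucleophilic diene terminus C10 to the nitroalkene beta carbon C5 and C7 to C6 on the diene face that carries the tether (fixed by C11), so that C4 is forced exo, the nitro group ends endo (E alkene), and C5, C6, C7 and C10 are set in one step.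

Step 15
Reactants: 25 nitro adduct
Product: 27 amino alcohol (endo C6–NH2; C7–OH; C1–OTBS; C2/C3 acetonide), via amino silyl ether 26 (not isolated)
Conditions: Zn dust, AcOH/THF, 0 °C to rt; then K2CO3, MeOH, rt
Reagents that add atoms: none
Why: Zinc in acetic acid reduces the secondary nitro group to the amine with retention at C6 before any base is present, so that no retro-Henry opening can occur, and mild methanolysis then removes only the labile tertiary trimethylsilyl ether.

Step 16
Reactants: 27 amino alcohol
Product: 29 protected tricyclic enone (bicyclo[3.1.1]heptenone fused to the seven-membered ring; C1–OTBS; C2/C3 acetonide), via diazonium acetate 28 (not isolated)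
Conditions: NaNO2, AcOH/H2O (1:1), 0 °C
Reagents that add atoms: none
Why: Nitrosation of the primary amine gives the endo C6 diazonium ion, and as N2 leaves, the C7–C11 bond, which lies close to anti-periplanar to the endo C6–N bond, shifts to C6 while the C7 hydroxyl oxygen donates, giving the protonated ketone and then the C7 enone conjugated with C8=C9. The closest known reaction type is the Tiffeneau–Demjanov (semipinacol) deamination of cyclic 2-amino alcohols with ring contraction. The cyclobutane C5–C6–C11–C10 is not closed by a cyclisation but results from contraction of the five-membered ring C7–C6–C5–C10–C11 through this 1,2-alkyl shift, C7 passing into the six-membered enone ring. C6 is the only new stereocentre; C11 enters anti to the departing nitrogen (inversion at C6, retention at C11) and the bicyclic frame allows no other outcome. The step needs migration of C11 and not of the vinylic C8, and no capture of a free C6 cation by solvent or by hydride shift. This is secured by the endo position of nitrogen, which follows from the E nitroalkene and the tether-enforced exo position of C4 in step 14, and by the hydroxyl push and the enone conjugation gained.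

Step 17
Reactants: 29 silyl-protected enone
Product: 30 C1 alcohol (C2/C3 acetonide retained)
Conditions: TBAF, THF, 0 °C to rt
Reagents that add atoms: none
Why: Fluoride-mediated desilylation frees the C1 hydroxyl, which lies on the face away from the enone bridge and cannot add to it, while acetonide and enone are inert.

Step 18
Reactants: 30 C1 alcohol; 31 angelic acid
Product: 33 C1 angelate, via mixed anhydride 32 (not isolated)
Conditions: 2,4,6-trichlorobenzoyl chloride, Et3N, toluene, rt; then 30, 80 °C
Reagents that add atoms: none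
Why: Yamaguchi esterification through the mixed anhydride acylates the hindered C1 alcohol without a nucleophilic catalyst, which should avoid Z-to-E isomerisation of the angeloyl group.

Step 19
Reactants: 33 angelate acetonide
Product: 34 C2,C3-diol angelate
Conditions: AcOH/H2O (4:1), 45 °C
Reagents that add atoms: none
Why: Mild aqueous acid hydrolyses the cis-fused dioxolane, and the ester, the enone and the cyclobutane are expected to survive.

Step 20
Reactants: 34 diol; 35 isovaleric anhydride
Product: 36 CNP0251293.1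
Conditions: pyridine, DMAP (cat.), CH2Cl2, −20 °C
Reagents that add atoms: none
Why: Acylation under kinetic control should take place at the C2 hydroxyl, which is flanked by two CH groups, and not at the C3 hydroxyl, which is neopentyl (next to the C4 gem-dimethyl carbon).

**Compound list**

1 | (R)-2,3-O-isopropylideneglyceraldehyde [(4R)-2,2-dimethyl-1,3-dioxolane-4-carbaldehyde] | O=C[C@@H]1OC(C)(C)OC1 | starting material
2 | prenyl bromide (1-bromo-3-methylbut-2-ene) | CC(C)=CCBr | starting material
3 | prenylzinc bromide, Me2C=CHCH2ZnBr | CC(C)=CC[Zn]Br | intermediate (not isolated)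
4 | (1S)-1-[(4R)-2,2-dimethyl-1,3-dioxolan-4-yl]-2,2-dimethylbut-3-en-1-ol (C2/C3 anti) | C1[C@@H](OC(C)(C)O1)[C@@H](O)C(C)(C)C=C | intermediate
5 | (2R,3S)-4,4-dimethylhex-5-ene-1,2,3-triol | OC[C@@H](O)[C@@H](O)C(C)(C)C=C | intermediate
6 | (2R,3S)-1-[(tert-butyldiphenylsilyl)oxy]-4,4-dimethylhex-5-ene-2,3-diol | CC(C)(C)[Si](c1ccccc1)(c1ccccc1)OC[C@@H](O)[C@@H](O)C(C)(C)C=C | intermediate
7 | tert-butyl{[(4R,5S)-2,2-dimethyl-5-(2-methylbut-3-en-2-yl)-1,3-dioxolan-4-yl]methoxy}diphenylsilane (cis-dioxolane) | CC(C)(C)[Si](c1ccccc1)(c1ccccc1)OC[C@@H](O2)[C@@H](OC2(C)C)C(C)(C)C=C | intermediate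
8 | [(4R,5S)-2,2-dimethyl-5-(2-methylbut-3-en-2-yl)-1,3-dioxolan-4-yl]methanol | OC[C@@H](O1)[C@@H](OC1(C)C)C(C)(C)C=C | intermediate
9 | (4S,5S)-2,2-dimethyl-5-(2-methylbut-3-en-2-yl)-1,3-dioxolane-4-carbaldehyde (cis) | O=C[C@@H](O1)[C@@H](OC1(C)C)C(C)(C)C=C | intermediate
10 | 3-methylcyclopent-2-en-1-one | CC1=CC(=O)CC1 | starting material
11 | lithium 4-methylcyclopenta-1,4-dien-1-olate (cross-conjugated dienolate of 10) | [Li]OC1=CCC(C)=C1 | intermediate (not isolated)
12 | 3,5-dimethylcyclopent-2-en-1-one (racemic) | CC1CC(C)=CC1=O | intermediate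
13 | lithium 2,4-dimethylcyclopenta-1,4-dien-1-olate (enolate of 12) | [Li]OC1=C(C)CC(C)=C1 | intermediate (not isolated)
14 | (5S)-5-{(R)-[(4R,5S)-2,2-dimethyl-5-(2-methylbut-3-en-2-yl)-1,3-dioxolan-4-yl](hydroxy)methyl}-3,5-dimethylcyclopent-2-en-1-one (C11 as in target, C1 epimeric) | O[C@H]([C@]1(C)CC(C)=CC1=O)[C@@H](O2)[C@@H](OC2(C)C)C(C)(C)C=C | intermediate
15 | (5R)-5-{[(4S,5S)-2,2-dimethyl-5-(2-methylbut-3-en-2-yl)-1,3-dioxolan-4-yl]carbonyl}-3,5-dimethylcyclopent-2-en-1-one | O=C([C@]1(C)CC(C)=CC1=O)[C@@H](O2)[C@@H](OC2(C)C)C(C)(C)C=C | intermediate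
16 | (5S)-5-{(S)-[(4R,5S)-2,2-dimethyl-5-(2-methylbut-3-en-2-yl)-1,3-dioxolan-4-yl](hydroxy)methyl}-3,5-dimethylcyclopent-2-en-1-one (C1 as in target) | O[C@@H]([C@]1(C)CC(C)=CC1=O)[C@@H](O2)[C@@H](OC2(C)C)C(C)(C)C=C | intermediate
17 | C1 tert-butyldimethylsilyl ether of 16 (C11 S, C1 S, dioxolane 4S,5S) | CC(C)(C)[Si](C)(C)O[C@@H]([C@]1(C)CC(C)=CC1=O)[C@@H](O2)[C@@H](OC2(C)C)C(C)(C)C=C | intermediate
18 | vicinal diol from 17 (CH=CH2 converted to CH(OH)CH2OH, new carbinol centre unspecified) | CC(C)(C)[Si](C)(C)O[C@@H]([C@]1(C)CC(C)=CC1=O)[C@@H](O2)[C@@H](OC2(C)C)C(C)(C)C(O)CO | intermediate (not isolated)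
19 | C5 aldehyde (17 with CH=CH2 replaced by CH=O, stereocentres unchanged) | CC(C)(C)[Si](C)(C)O[C@@H]([C@]1(C)CC(C)=CC1=O)[C@@H](O2)[C@@H](OC2(C)C)C(C)(C)C=O | intermediate
20 | nitromethane | C[N+](=O)[O-] | starting material
21 | nitro alcohol (C5 carbinol unspecified, C6 CH2NO2) | CC(C)(C)[Si](C)(C)O[C@@H]([C@]1(C)CC(C)=CC1=O)[C@@H](O2)[C@@H](OC2(C)C)C(C)(C)C(O)C[N+](=O)[O-] | intermediate (not isolated)
22 | nitro mesylate (methanesulfonate of 21) | CC(C)(C)[Si](C)(C)O[C@@H]([C@]1(C)CC(C)=CC1=O)[C@@H](O2)[C@@H](OC2(C)C)C(C)(C)C(OS(C)(=O)=O)C[N+](=O)[O-] | intermediate (not isolated)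
23 | E-nitroalkene (C5=C6–NO2) with 5,5-disubstituted 3-methylcyclopent-2-enone, C1–OTBS, C2/C3 cis-acetonide | CC(C)(C)[Si](C)(C)O[C@@H]([C@]1(C)CC(C)=CC1=O)[C@@H](O2)[C@@H](OC2(C)C)C(C)(C)/C=C/[N+](=O)[O-] | intermediate
24 | 1-(trimethylsiloxy)-3-methylcyclopenta-1,3-diene with quaternary C11 carrying the tethered E-nitroalkene | CC(C)(C)[Si](C)(C)O[C@@H]([C@]1(C)C=C(C)C=C1O[Si](C)(C)C)[C@@H](O2)[C@@H](OC2(C)C)C(C)(C)/C=C/[N+](=O)[O-] | intermediate (not isolated)
25 | nitro Diels–Alder adduct: norbornene (bridgeheads C7–OSiMe3 and C10–H, bridge C11, alkene C8=C9, saturated bridge C5–C6) fused through C5, C10, C11 to the seven-membered ring; C4 exo on C5, NO2 endo on C6, C1–OTBS, C2/C3 cis-acetonide | CC(C)(C)[Si](C)(C)O[C@@H]1[C@@H](O4)[C@@H](OC4(C)C)C(C)(C)[C@@H]2[C@@H]([N+](=O)[O-])[C@@]3(O[Si](C)(C)C)C=C(C)[C@@H]2[C@@]13C | intermediate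
26 | endo C6 amine with C7–OSiMe3 (otherwise as 25) | CC(C)(C)[Si](C)(C)O[C@@H]1[C@@H](O4)[C@@H](OC4(C)C)C(C)(C)[C@@H]2[C@@H](N)[C@@]3(O[Si](C)(C)C)C=C(C)[C@@H]2[C@@]13C | intermediate (not isolated)
27 | norbornenyl amino alcohol: endo C6–NH2, bridgehead C7–OH, C1–OTBS, C2/C3 cis-acetonide | CC(C)(C)[Si](C)(C)O[C@@H]1[C@@H](O4)[C@@H](OC4(C)C)C(C)(C)[C@@H]2[C@@H](N)[C@@]3(O)C=C(C)[C@@H]2[C@@]13C | intermediate
28 | endo C6 diazonium acetate of 27 | CC(C)(C)[Si](C)(C)O[C@@H]1[C@@H](O4)[C@@H](OC4(C)C)C(C)(C)[C@@H]2[C@@H]([N+]#N)[C@@]3(O)C=C(C)[C@@H]2[C@@]13C.CC(=O)[O-] | intermediate (not isolated)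
29 | protected tricyclic enone: bicyclo[3.1.1]hept-3-en-2-one (C7 ketone, C8=C9 methyl alkene, cyclobutane C5–C6–C11–C10) fused to the seven-membered ring; C1–OTBS, C2/C3 cis-acetonide | CC(C)(C)[Si](C)(C)O[C@@H]1[C@@H](O4)[C@@H](OC4(C)C)C(C)(C)[C@@H]2[C@H]3C(=O)C=C(C)[C@@H]2[C@@]13C | intermediate
30 | C1 alcohol of 29 (acetonide retained) | O[C@@H]1[C@@H](O4)[C@@H](OC4(C)C)C(C)(C)[C@@H]2[C@H]3C(=O)C=C(C)[C@@H]2[C@@]13C | intermediate
31 | angelic acid [(Z)-2-methylbut-2-enoic acid] | C/C=C(/C)C(=O)O | starting material
32 | angelic 2,4,6-trichlorobenzoic mixed anhydride | C/C=C(/C)C(=O)OC(=O)c1c(Cl)cc(Cl)cc1Cl | intermediate (not isolated)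
33 | C1 angelate, C2/C3 acetonide | C/C=C(/C)C(=O)O[C@@H]1[C@@H](O4)[C@@H](OC4(C)C)C(C)(C)[C@@H]2[C@H]3C(=O)C=C(C)[C@@H]2[C@@]13C | intermediate
34 | C1 angelate C2,C3-diol | C/C=C(/C)C(=O)O[C@@H]1[C@@H](O)[C@@H](O)C(C)(C)[C@@H]2[C@H]3C(=O)C=C(C)[C@@H]2[C@@]13C | intermediate
35 | isovaleric anhydride (3-methylbutanoic anhydride) | CC(C)CC(=O)OC(=O)CC(C)C | starting material
36 | CNP0251293.1 (C1 angelate, C2 isovalerate, C3 hydroxyl) | C/C=C(/C)C(=O)O[C@@H]1[C@@H](OC(=O)CC(C)C)[C@@H](O)C(C)(C)[C@@H]2[C@H]3C(=O)C=C(C)[C@@H]2[C@@]13C | target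

**Step count and risks**

Total step count: 20. Longest linear sequence: 19 (steps 1–6 and 8–20; step 7 is the one-step branch).

Steps most likely to fail:

Step 16. Loss of nitrogen may run ahead of the C11 shift. A free C6 cation could then be captured by acetate or water, relieved by a hydride shift, or relieved by migration of the vinylic C8, which would give a rearranged norbornenone.

Step 14. The dienol ether may form with the exocyclic double bond, or the nitroalkene may be consumed by amine- or silyl-triflate-induced oligomerisation faster than the seven-membered ring closes. Fallback: use a more robust dienophile and introduce nitrogen by Curtius rearrangement. Setting out from 19, Wittig olefination with allyl (triphenylphosphoranylidene)acetate (toluene, 80 °C) should give the allyl E-enoate F1. TMSOTf/Et3N and then heating (toluene, 110 °C) should give the Diels–Alder adduct with the endo C6 allyl ester F2. Pd(PPh3)4/morpholine (THF, rt) frees the endo C6 carboxylic acid F3. Diphenylphosphoryl azide/Et3N (toluene, rt) gives the acyl azide F4, which at 80 °C rearranges with retention at C6 to the endo C6 isocyanate F5, and this is trapped with allyl alcohol as the allyl carbamate F6. Pd(PPh3)4/morpholine then releases the amine, and the route is rejoined at 26 (desilylated to 27 as in the second stage of step 15).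

Step 8. Pairing of the faces of a tetrasubstituted enolate and a hindered aldehyde may be weak, which would lose control at C11. Retro-aldol cleavage on warming and base-induced epimerisation of the cis-dioxolane aldehyde are further risks. Fallback: make the quaternary centre by alkylation instead of by the aldol. Setting out from 10 and 9, the less hindered lithium enolate of 10 (LiN(iPr)2, THF, −78 °C) should add to 9 under Felkin–Anh control and give the aldol adduct F7. Dess–Martin oxidation gives the enolisable beta-diketone F8. C-methylation of its chelated enolate (K2CO3, MeI, acetone, rt) is expected to occur anti to the tert-alkyl group that the cis-dioxolane holds over one face; the C11 epimers are separated if necessary, and the route is rejoined at 15.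

**Further compounds**

F1 | step 14 | allyl E-enoate (C5=C6–CO2allyl) | CC(C)(C)[Si](C)(C)O[C@@H]([C@]1(C)CC(C)=CC1=O)[C@@H](O2)[C@@H](OC2(C)C)C(C)(C)/C=C/C(=O)OCC=C
F2 | step 14 | Diels–Alder adduct with endo C6 allyl ester and C7–OSiMe3 | CC(C)(C)[Si](C)(C)O[C@@H]1[C@@H](O4)[C@@H](OC4(C)C)C(C)(C)[C@@H]2[C@@H](C(=O)OCC=C)[C@@]3(O[Si](C)(C)C)C=C(C)[C@@H]2[C@@]13C
F3 | step 14 | endo C6 carboxylic acid | CC(C)(C)[Si](C)(C)O[C@@H]1[C@@H](O4)[C@@H](OC4(C)C)C(C)(C)[C@@H]2[C@@H](C(=O)O)[C@@]3(O[Si](C)(C)C)C=C(C)[C@@H]2[C@@]13C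
F4 | step 14 | acyl azide | CC(C)(C)[Si](C)(C)O[C@@H]1[C@@H](O4)[C@@H](OC4(C)C)C(C)(C)[C@@H]2[C@@H](C(=O)N=[N+]=[N-])[C@@]3(O[Si](C)(C)C)C=C(C)[C@@H]2[C@@]13C
F5 | step 14 | endo C6 isocyanate | CC(C)(C)[Si](C)(C)O[C@@H]1[C@@H](O4)[C@@H](OC4(C)C)C(C)(C)[C@@H]2[C@@H](N=C=O)[C@@]3(O[Si](C)(C)C)C=C(C)[C@@H]2[C@@]13C
F6 | step 14 | allyl carbamate | CC(C)(C)[Si](C)(C)O[C@@H]1[C@@H](O4)[C@@H](OC4(C)C)C(C)(C)[C@@H]2[C@@H](NC(=O)OCC=C)[C@@]3(O[Si](C)(C)C)C=C(C)[C@@H]2[C@@]13C
F7 | step 8 | aldol adduct of 10 and 9 (C11–H, configuration at C11 unspecified) | O[C@H](C1CC(C)=CC1=O)[C@@H](O2)[C@@H](OC2(C)C)C(C)(C)C=C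
F8 | step 8 | beta-diketone (C11–H, enolisable) | O=C(C1CC(C)=CC1=O)[C@@H](O2)[C@@H](OC2(C)C)C(C)(C)C=C
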